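## Structural features

The target is a linear trimer of three 2-(4-hydroxyphenyl)chroman units with 5,7-dioxygenated A rings: the upper unit (ring U) is bonded through C4 to C8 of the middle unit (ring M), and ring M through C4 to C8 of the lower unit (ring L), which ends in a free flavan-3,4-diol. There are nine stereocentres: U is (2S,3S,4R), M is (2R,3R,4S), L is (2S,3S,4R). In U and in M the three contiguous centres C2, C3 and C4 are all-cis (C2 aryl, C3 OH and the C4 interflavan aryl on one face), and the two triads have opposite absolute sense; L is 2,3-cis-3,4-trans and shares the C2/C3 sense of U. Each interflavan bond joins a tertiary benzylic C4 to an A-ring carbon flanked by two oxygens and lies next to the peri C5 oxygen, so both bonds are very congested; they are also cis to O3, the opposite of what addition of an arene to a C4 cation gives (anti to O3). Fragile groups are the C4–OH of ring L (benzylic on a phloroglucinol ring, ionised by acid and open to hydrogenolysis), the acid-labile interflavan bonds and the nine oxidation-prone phenols. The real difficulty is the pair of all-cis triads with 3,4-cis interflavan bonds, in opposite enantiomeric series, next to an acid-labile terminus. The key step exploits the fact that in each all-cis unit the C3 carbinol is flanked by C2–H (benzylic, bonded to O1) and C4–H (diarylmethine): at the C3-ketone level both are α-acidic, so the whole triad becomes stereochemically labile and can be set at once by a catalyst-controlled dynamic kinetic hydrogenation, and the C4–C8 bond becomes an α-aryl ketone bond that can be made by enolate arylation under base.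

## Logic of the disconnections

21 to 20: the twelve O–CH2Ph bonds are cut. All nine phenols and O3 of ring U, O3 and O4 of ring L are carried as benzyl ethers, which tolerate base, organopalladium and ruthenium hydride chemistry and fall in one operation. The demand on the forward step is that hydrogenolysis spares the benzylic C4–O bond of ring L.

20 to 19 (key disconnection): the C3–H and O–H bonds of ring M are removed, which erases C2, C3 and C4 of ring M together. In one sentence, the route is a catalyst-controlled dynamic kinetic hydrogenation of a stereochemically labile 4-(flavan-8-yl)flavan-3-one. The gain is that three stereocentres, and any need for an enantiopure middle monomer, disappear. The forward step must epimerise C2 and C4 faster than it reduces, and the catalyst must override the resident rings U and L.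

19 to 18 and 12: the C4(M)–C8(L) bond is cut with C4 as enolate carbon and C8 as aryl bromide, the reverse of the usual polarity. At the ketone level this bond is made with base only, its configuration is irrelevant because it is set afterwards, and the bromide fixes C8 regiochemistry. The trimer falls to a dimer and a monomer. The forward step is a palladium-catalysed coupling of a hindered bromide with regioselective enolisation at C4.

18 to 17 to 16: the dioxolane C–O bonds and the O3(U)–benzyl bond are cut. Ring M must be an inert ketal while its C8–Br is coupled and a ketone afterwards; the free OH of ring U is capped as a benzyl ether that leaves in the last step. The hydrolysis must be mild enough for the interflavan bond.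

16 to 15: the same operation as the key step, on ring U, erases C2, C3 and C4 of ring U. C2 of the ketal ring is left racemic on purpose, because it becomes labile again in 19.

15 to 8 and 14: the C4(U)–C8(M) bond is cut in the same enolate/aryl bromide sense. Because the ketone of 14 is masked, 14 can act only as the electrophile and 8 only as the nucleophile. Both partners are monomers.

14 to 13 to 8: the C8–Br bond and the ketal C–O bonds are cut. Bromination at the monomer stage secures C8 over C6 before any other A ring is present.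

12 to 11 to 10 to 9 to 8: the O3–benzyl bond, the C4–O bond (hydride abstraction and capture by benzyl alcohol anti to O3, which sets C4 of ring L), the C8–Br bond, and the C3–H/O–H bonds (dynamic kinetic hydrogenation, which sets C2 and C3 of ring L) are cut in turn. All later steps are basic or neutral, as the C4–O bond requires.

8 to 7 to 5 to 3 to 1 and 2: the racemic ketone 8, the single building block for all three units, is traced through C3 oxidation, hydroboration of the C3=C4 bond, reductive ring closure of a chalcone (O1–C2 bond) and an aldol condensation (C2–C3 bond of the propenone) to two catalogue aromatics. No stereocontrol is needed in this part.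

## Other disconnections considered

Alternative 1: the first idea is to cut both C4–C8 bonds as C4 cation plus nucleophilic arene. The forward key step would be Lewis-acid ionisation (TMSOTf) of a C4 ether such as A1 and Friedel–Crafts capture by C8–H of the next unit. The arene enters anti to O3, so each junction would be formed 3,4-trans, whereas both junctions of the target are 3,4-cis. The same Lewis acid would also ionise the C4–O bond of ring L. The chosen plan sets C4 after the bond exists and uses no acid.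

Alternative 2: the same bonds are cut with C8 as a carbanion. After bromine–lithium exchange at C8 of the neighbouring unit, addition to the C4 carbonyl of a ketone such as A2 and ionic hydrogenation (Et3SiH, CF3CO2H) of the C4–OH so created would deliver hydride anti to O3 and give the all-cis relation. The relative configuration is right in principle. However, both enantiomeric 2,3-cis monomers would have to be made separately, and the middle unit would have to serve first as C8 nucleophile and then as C4 ketone. The silane/acid step would also reduce the C4–O bond of ring L, which would force a late C4 oxidation next to two tertiary, doubly benzylic C4–H bonds. The chosen plan is shorter, takes all three units from one racemic ketone, and stays basic.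

Alternative 3: ring C of each all-cis unit is cut at O1–C2 and C3–C4. The forward key step would be acid ionisation of a benzhydrol such as A3 to the o-quinone methide A4 and inverse-demand hetero-Diels–Alder reaction with the (Z)-enol acetate A5, which would close ring C and create three stereocentres at once. The grounds against it are structural. The peri C5 benzyloxy group makes the geometry of A4 ambiguous. A stepwise cationic pathway with acetoxy participation would favour 2,3-trans. Enantiofacial control would be needed twice with opposite sense. The acid that ionises A3 would also ionise the C4–O bond of ring L. The triad would probably need correction through the C3 ketone anyway, and the chosen plan goes there directly.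

Key step: step 16

Assumption on starting material: 1 is taken as the catalogue compound 2'-hydroxy-4',6'-bis(benzyloxy)acetophenone.

Assumption on the catalyst: the sense of induction of the ruthenium catalyst in steps 5/12 is assigned by analogy with 2-arylcycloalkanones; if it were reversed on the chromanone, the other antipode would be used in those steps. Step 16 is written for the catalyst enantiomer that delivers the drawn configuration. Xyl-SDP is 7,7'-bis[di(3,5-dimethylphenyl)phosphino]-1,1'-spirobiindane and DPEN is 1,2-diphenylethane-1,2-diamine.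

## Route

Step 1
Reactants: 1 1-[2,4-bis(benzyloxy)-6-hydroxyphenyl]ethan-1-one; 2 4-(benzyloxy)benzaldehyde
Product: 3 (E)-1-[2,4-bis(benzyloxy)-6-hydroxyphenyl]-3-[4-(benzyloxy)phenyl]prop-2-en-1-one
Conditions: KOH (50% aq.), EtOH/THF, rt
Reagents that add atoms: none
Why: Claisen–Schmidt aldol condensation; the hydrogen-bonded 2'-hydroxychalcone is the stable (E)-enone and no stereocentre is formed.

Step 2
Reactants: 3 (E)-1-[2,4-bis(benzyloxy)-6-hydroxyphenyl]-3-[4-(benzyloxy)phenyl]prop-2-en-1-one
Product: 5 rac-5,7-bis(benzyloxy)-2-[4-(benzyloxy)phenyl]-2H-chromene, via allylic alcohol 4 (not isolated)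
Conditions: NaBH4, i-PrOH/THF, 0 °C to 70 °C; then AcOH, rt
Reagents that add atoms: none
Why: 1,2-reduction of the 2'-hydroxychalcone carbonyl gives 4, which loses water and closes through the phenol oxygen onto the allylic terminus (the known reductive cyclisation of 2'-hydroxychalcones to flav-3-enes); C2 is formed racemic, which is what the route needs.

Step 3
Reactants: 5 rac-5,7-bis(benzyloxy)-2-[4-(benzyloxy)phenyl]-2H-chromene
Product: 7 rac-(2R,3S)-5,7-bis(benzyloxy)-2-[4-(benzyloxy)phenyl]chroman-3-ol, via 3-borylflavan 6 (not isolated)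
Conditions: BH3·THF, THF, 0 °C to rt; then NaOH (3 M), H2O2 (30%), 0 °C to rt
Reagents that add atoms: borane–tetrahydrofuran (B.C1CCOC1; boron of 6); hydrogen peroxide (OO; oxygen of the 3-OH)
Why: Hydroboration–oxidation of the styrene-type C3=C4 bond places boron at C3 (hydrogen at the benzylic C4) anti to the C2 aryl group, and oxidation with retention gives the 2,3-trans alcohol; this configuration is erased in step 4.

Step 4
Reactants: 7 rac-(2R,3S)-5,7-bis(benzyloxy)-2-[4-(benzyloxy)phenyl]chroman-3-ol
Product: 8 rac-5,7-bis(benzyloxy)-2-[4-(benzyloxy)phenyl]chroman-3-one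
Conditions: Dess–Martin periodinane, CH2Cl2 (water-saturated), rt
Reagents that add atoms: none
Why: Dess–Martin oxidation of the secondary alcohol under neutral conditions is the standard access to flavan-3-ones; the racemic ketone is the common precursor of all three units.

Step 5
Reactants: 8 rac-5,7-bis(benzyloxy)-2-[4-(benzyloxy)phenyl]chroman-3-one
Product: 9 (2S,3S)-5,7-bis(benzyloxy)-2-[4-(benzyloxy)phenyl]chroman-3-ol
Conditions: H2 (50 atm), RuCl2[(S)-Xyl-SDP][(R,R)-DPEN] (0.5 mol%), t-BuOK (20 mol%), i-PrOH/toluene, 25 °C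
Reagents that add atoms: none
Why: Noyori-type asymmetric hydrogenation with dynamic kinetic resolution of an α-aryl cyclic ketone: t-BuOK racemises C2 through the enolate, the ruthenium hydride accepts the (2S)-ketone and delivers hydride to the Re face of C3=O anti to the pseudo-equatorial aryl group, which gives the 2,3-cis (2S,3S) alcohol.

Step 6
Reactants: 9 (2S,3S)-5,7-bis(benzyloxy)-2-[4-(benzyloxy)phenyl]chroman-3-ol
Product: 10 (2S,3S)-5,7-bis(benzyloxy)-2-[4-(benzyloxy)phenyl]-8-bromochroman-3-ol
Conditions: NBS (1.0 equiv), CH2Cl2, −78 °C to −20 °C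
Reagents that add atoms: N-bromosuccinimide (O=C1CCC(=O)N1Br)
Why: Electrophilic aromatic bromination; in 5,7-bis(benzyloxy)flavans C8 (between the ring oxygen and one benzyloxy group) reacts ahead of C6 (between two benzyloxy groups), so one equivalent at low temperature should give the 8-bromide.

Step 7
Reactants: 10 (2S,3S)-5,7-bis(benzyloxy)-2-[4-(benzyloxy)phenyl]-8-bromochroman-3-ol
Product: 11 (2S,3S,4R)-4,5,7-tris(benzyloxy)-2-[4-(benzyloxy)phenyl]-8-bromochroman-3-ol
Conditions: DDQ (1.5 equiv), BnOH (5 equiv), 4 Å molecular sieves, CH2Cl2, rt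
Reagents that add atoms: benzyl alcohol (OCc1ccccc1)
Why: DDQ abstracts hydride from C4 (benzylic oxidation assisted by the A-ring oxygens) and benzyl alcohol adds to the cationic C4 anti to the axial C3–OH, the known C4 alkoxylation of 2,3-cis flavan-3-ols; this sets the 3,4-trans (4R) centre of ring L.

Step 8
Reactants: 11 (2S,3S,4R)-4,5,7-tris(benzyloxy)-2-[4-(benzyloxy)phenyl]-8-bromochroman-3-ol
Product: 12 (2S,3S,4R)-3,4,5,7-tetrakis(benzyloxy)-2-[4-(benzyloxy)phenyl]-8-bromochromane
Conditions: NaH, BnBr, n-Bu4NI (cat.), DMF, 0 °C to rt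
Reagents that add atoms: benzyl bromide (BrCc1ccccc1)
Why: Williamson etherification of the C3 alkoxide; the aryl bromide and the C4 ether are stable to these conditions and no stereocentre is touched.

Step 9
Reactants: 8 rac-5,7-bis(benzyloxy)-2-[4-(benzyloxy)phenyl]chroman-3-one
Product: 13 rac-5,7-bis(benzyloxy)-2-[4-(benzyloxy)phenyl]spiro[chromane-3,2'-[1,3]dioxolane]
Conditions: (TMSOCH2)2 (3 equiv), TMSOTf (10 mol%), CH2Cl2, −78 °C to −20 °C; then pyridine
Reagents that add atoms: 1,2-bis(trimethylsilyloxy)ethane (C[Si](C)(C)OCCO[Si](C)(C)C)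
Why: Noyori ketalisation under aprotic conditions masks the enolisable ketone so that this unit can later serve only as the aryl bromide partner.

Step 10
Reactants: 13 rac-5,7-bis(benzyloxy)-2-[4-(benzyloxy)phenyl]spiro[chromane-3,2'-[1,3]dioxolane]
Product: 14 rac-5,7-bis(benzyloxy)-2-[4-(benzyloxy)phenyl]-8-bromospiro[chromane-3,2'-[1,3]dioxolane]
Conditions: NBS (1.0 equiv), CH2Cl2, −78 °C to −20 °C
Reagents that add atoms: N-bromosuccinimide (O=C1CCC(=O)N1Br)
Why: Same C8-selective electrophilic bromination as in step 6, done on the monomer so that no other A ring competes; the ketal is inert to NBS.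

Step 11
Reactants: 8 rac-5,7-bis(benzyloxy)-2-[4-(benzyloxy)phenyl]chroman-3-one; 14 rac-5,7-bis(benzyloxy)-2-[4-(benzyloxy)phenyl]-8-bromospiro[chromane-3,2'-[1,3]dioxolane]
Product: 15 5,7-bis(benzyloxy)-2-[4-(benzyloxy)phenyl]-4-{5,7-bis(benzyloxy)-2-[4-(benzyloxy)phenyl]spiro[chromane-3,2'-[1,3]dioxolan]-8-yl}chroman-3-one (C2 and C4 of the ketone ring labile; ketal ring racemic at C2)
Conditions: Pd(OAc)2 (5 mol%), P(t-Bu)3·HBF4 (10 mol%), NaOt-Bu (2.5 equiv), toluene (degassed), 80 °C; then aq. NH4Cl
Reagents that add atoms: none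
Why: Palladium-catalysed ketone α-arylation (Buchwald–Hartwig type): zerovalent palladium inserts into the C8–Br bond of 14, the C4 enolate of 8 (the benzylic and more acidic α-position, whereas C2 is tertiary) is transferred to palladium, and reductive elimination forms the C4(U)–C8(M) bond; no stereocontrol is needed because C2 and C4 of the new ketone stay labile.

Step 12
Reactants: 15 dimeric ketone (ring U as the C3 ketone; ring M as the ketal)
Product: 16 (2S,3S,4R)-5,7-bis(benzyloxy)-2-[4-(benzyloxy)phenyl]-4-{(2RS)-5,7-bis(benzyloxy)-2-[4-(benzyloxy)phenyl]spiro[chromane-3,2'-[1,3]dioxolan]-8-yl}chroman-3-ol (both C2 epimers of the ketal ring)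
Conditions: H2 (50 atm), RuCl2[(S)-Xyl-SDP][(R,R)-DPEN] (2 mol%), t-BuOK (0.5 equiv), i-PrOH/toluene, 30 °C
Reagents that add atoms: none
Why: Same dynamic kinetic hydrogenation as the key step with the catalyst antipode of step 5: base equilibrates C2 and C4 of ring U, and hydride goes to the Re face of C3=O anti to both pseudo-equatorial aryl groups, which sets the all-cis (2S,3S,4R) triad; C2 of the ketal ring stays racemic and is equilibrated later in 19.

Step 13
Reactants: 16 dimeric alcohol (ring U all-cis with free 3-OH; ring M as the ketal)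
Product: 17 (2S,3S,4R)-3,5,7-tris(benzyloxy)-2-[4-(benzyloxy)phenyl]-4-{(2RS)-5,7-bis(benzyloxy)-2-[4-(benzyloxy)phenyl]spiro[chromane-3,2'-[1,3]dioxolan]-8-yl}chromane
Conditions: NaH, BnBr, n-Bu4NI (cat.), DMF/THF, 0 °C to rt
Reagents that add atoms: benzyl bromide (BrCc1ccccc1)
Why: Williamson etherification; the benzyl ether shields the secondary alcohol from palladium-mediated oxidation in step 15 and leaves in the final hydrogenolysis.

Step 14
Reactants: 17 dimeric benzyl ether (ring M as the ketal)
Product: 18 (2RS)-5,7-bis(benzyloxy)-2-[4-(benzyloxy)phenyl]-8-{(2S,3S,4R)-3,5,7-tris(benzyloxy)-2-[4-(benzyloxy)phenyl]chroman-4-yl}chroman-3-one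
Conditions: p-TsOH·H2O (0.2 equiv), THF/H2O (5:1), 45 °C
Reagents that add atoms: water (O)
Why: Acid-catalysed ketal hydrolysis frees the ring M ketone; dilute aqueous acid is far weaker than the anhydrous Lewis acids needed to cleave a benzylated interflavan bond, and ring L is not yet present.

Step 15
Reactants: 18 dimeric ketone (ring M as the C3 ketone carrying ring U at C8); 12 (2S,3S,4R)-3,4,5,7-tetrakis(benzyloxy)-2-[4-(benzyloxy)phenyl]-8-bromochromane
Product: 19 5,7-bis(benzyloxy)-2-[4-(benzyloxy)phenyl]-4-{(2S,3S,4R)-3,4,5,7-tetrakis(benzyloxy)-2-[4-(benzyloxy)phenyl]chroman-8-yl}-8-{(2S,3S,4R)-3,5,7-tris(benzyloxy)-2-[4-(benzyloxy)phenyl]chroman-4-yl}chroman-3-one (C2 and C4 of the ketone ring labile)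
Conditions: Pd(OAc)2 (5 mol%), P(t-Bu)3·HBF4 (10 mol%), NaOt-Bu (2.5 equiv), toluene (degassed), 80 °C; then aq. NH4Cl
Reagents that add atoms: none
Why: Second palladium-catalysed ketone α-arylation: the C4 enolate of ring M (its only CH2 α-position) couples with the C8 bromide 12 to form the C4(M)–C8(L) bond; the basic medium leaves the C4–O bond of ring L and all existing stereocentres untouched.

Step 16
Reactants: 19 trimeric ketone (ring M as the C3 ketone between resolved rings U and L)
Product: 20 (2R,3R,4S)-5,7-bis(benzyloxy)-2-[4-(benzyloxy)phenyl]-4-{(2S,3S,4R)-3,4,5,7-tetrakis(benzyloxy)-2-[4-(benzyloxy)phenyl]chroman-8-yl}-8-{(2S,3S,4R)-3,5,7-tris(benzyloxy)-2-[4-(benzyloxy)phenyl]chroman-4-yl}chroman-3-ol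
Conditions: H2 (50 atm), RuCl2(Xyl-SDP)(DPEN) (2 mol%; matched diphosphine/diamine pair, in the antipode that leads to the (2R,3R,4S) triad), t-BuOK (0.5 equiv), i-PrOH/toluene, 30 °C
Reagents that add atoms: none
Why: t-BuOK interconverts all stereoisomers of 19 at C2 and C4 of ring M through the two enolates (C4–H is a diarylmethine α to C=O, C2–H is benzylic, α-oxygenated and α to C=O), so the ketone reacts as one substrate. The divalent ruthenium hydride formed from the precatalyst, H2 and base transfers hydride and proton to C3=O in an outer-sphere six-membered transition state; the closest known reaction type is the Noyori-type asymmetric hydrogenation with dynamic kinetic resolution of 2-aryl- and 2,6-disubstituted cycloalkanones to all-cis cycloalkanols. No ring is closed. C3 is set by the catalyst, whose chosen antipode delivers hydride to the Si face of the carbonyl. C2 and C4 follow from that choice, because reduction is fastest for the 2,4-cis epimer with both aryl groups pseudo-equatorial and hydride enters anti to them (equatorial attack, axial carbinol), which gives the 2,3-cis-3,4-cis (2R,3R,4S) triad. The step needs epimerisation faster than reduction, which the acidity of both α-hydrogens should secure, and catalyst control over the resident rings U and L, which is expected because recognition takes place at the carbonyl and its two α-substituents. Chemoselectivity follows from the absence of any other carbonyl and the inertness of benzyl ethers to homogeneous ruthenium hydrides, and the basic medium spares the acid-labile C4–O bond of ring L.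

Step 17
Reactants: 20 protected trimer (twelve benzyl ethers; free 3-OH on ring M)
Product: 21 (2R,3R,4S)-2-(4-hydroxyphenyl)-4-[(2S,3S,4R)-3,4,5,7-tetrahydroxy-2-(4-hydroxyphenyl)chroman-8-yl]-8-[(2S,3S,4R)-3,5,7-trihydroxy-2-(4-hydroxyphenyl)chroman-4-yl]chromane-3,5,7-triol
Conditions: H2 (1 atm), Pd(OH)2/C, THF/MeOH/H2O (10:10:1), NaHCO3 (trace), rt
Reagents that add atoms: none
Why: Hydrogenolysis of the twelve benzyl ethers over Pd(OH)2/C under neutral, buffered conditions; the unhindered O–CH2Ph bonds should cleave well before the hindered secondary C4–O bond of ring L, and any transient ionisation at that carbon in the aqueous medium would be recaptured by water anti to O3, which is the configuration required.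

## Compound list

1 | 1-[2,4-bis(benzyloxy)-6-hydroxyphenyl]ethan-1-one | CC(=O)c1c(O)cc(OCc2ccccc2)cc1OCc1ccccc1 | starting material
2 | 4-(benzyloxy)benzaldehyde | O=Cc1ccc(OCc2ccccc2)cc1 | starting material
3 | (E)-1-[2,4-bis(benzyloxy)-6-hydroxyphenyl]-3-[4-(benzyloxy)phenyl]prop-2-en-1-one | O=C(/C=C/c1ccc(OCc2ccccc2)cc1)c1c(O)cc(OCc2ccccc2)cc1OCc1ccccc1 | intermediate
4 | rac-(E)-1-[2,4-bis(benzyloxy)-6-hydroxyphenyl]-3-[4-(benzyloxy)phenyl]prop-2-en-1-ol (allylic alcohol, not isolated) | OC(/C=C/c1ccc(OCc2ccccc2)cc1)c1c(O)cc(OCc2ccccc2)cc1OCc1ccccc1 | intermediate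
5 | rac-5,7-bis(benzyloxy)-2-[4-(benzyloxy)phenyl]-2H-chromene | C1(c2ccc(OCc3ccccc3)cc2)C=Cc2c(OCc3ccccc3)cc(OCc3ccccc3)cc2O1 | intermediate
6 | rac-2,3-trans-{5,7-bis(benzyloxy)-2-[4-(benzyloxy)phenyl]chroman-3-yl}borane (3-borylflavan, not isolated; one enantiomer drawn) | B[C@H]1Cc2c(OCc3ccccc3)cc(OCc3ccccc3)cc2O[C@@H]1c1ccc(OCc2ccccc2)cc1 | intermediate
7 | rac-(2R,3S)-5,7-bis(benzyloxy)-2-[4-(benzyloxy)phenyl]chroman-3-ol (2,3-trans; one enantiomer drawn) | O[C@H]1Cc2c(OCc3ccccc3)cc(OCc3ccccc3)cc2O[C@@H]1c1ccc(OCc2ccccc2)cc1 | intermediate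
8 | rac-5,7-bis(benzyloxy)-2-[4-(benzyloxy)phenyl]chroman-3-one | O=C1Cc2c(OCc3ccccc3)cc(OCc3ccccc3)cc2OC1c1ccc(OCc2ccccc2)cc1 | intermediate
9 | (2S,3S)-5,7-bis(benzyloxy)-2-[4-(benzyloxy)phenyl]chroman-3-ol | O[C@H]1Cc2c(OCc3ccccc3)cc(OCc3ccccc3)cc2O[C@H]1c1ccc(OCc2ccccc2)cc1 | intermediate
10 | (2S,3S)-5,7-bis(benzyloxy)-2-[4-(benzyloxy)phenyl]-8-bromochroman-3-ol | O[C@H]1Cc2c(OCc3ccccc3)cc(OCc3ccccc3)c(Br)c2O[C@H]1c1ccc(OCc2ccccc2)cc1 | intermediate
11 | (2S,3S,4R)-4,5,7-tris(benzyloxy)-2-[4-(benzyloxy)phenyl]-8-bromochroman-3-ol | Brc1c(OCc3ccccc3)cc(OCc3ccccc3)c2c1O[C@@H](c1ccc(OCc3ccccc3)cc1)[C@@H](O)[C@@H]2OCc1ccccc1 | intermediate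
12 | (2S,3S,4R)-3,4,5,7-tetrakis(benzyloxy)-2-[4-(benzyloxy)phenyl]-8-bromochromane | Brc1c(OCc3ccccc3)cc(OCc3ccccc3)c2c1O[C@@H](c1ccc(OCc3ccccc3)cc1)[C@@H](OCc1ccccc1)[C@@H]2OCc1ccccc1 | intermediate
13 | rac-5,7-bis(benzyloxy)-2-[4-(benzyloxy)phenyl]spiro[chromane-3,2'-[1,3]dioxolane] | C1COC2(O1)Cc1c(OCc3ccccc3)cc(OCc3ccccc3)cc1OC2c1ccc(OCc2ccccc2)cc1 | intermediate
14 | rac-5,7-bis(benzyloxy)-2-[4-(benzyloxy)phenyl]-8-bromospiro[chromane-3,2'-[1,3]dioxolane] | C1COC2(O1)Cc1c(OCc3ccccc3)cc(OCc3ccccc3)c(Br)c1OC2c1ccc(OCc2ccccc2)cc1 | intermediate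
15 | 5,7-bis(benzyloxy)-2-[4-(benzyloxy)phenyl]-4-{5,7-bis(benzyloxy)-2-[4-(benzyloxy)phenyl]spiro[chromane-3,2'-[1,3]dioxolan]-8-yl}chroman-3-one (C2 and C4 of the ketone ring labile; ketal ring racemic at C2) | O(Cc9ccccc9)c1ccc(C2Oc3c(c(OCc9ccccc9)cc(OCc9ccccc9)c3C3c4c(OCc9ccccc9)cc(OCc9ccccc9)cc4OC(c4ccc(OCc9ccccc9)cc4)C3=O)CC25OCCO5)cc1 | intermediate
16 | (2S,3S,4R)-5,7-bis(benzyloxy)-2-[4-(benzyloxy)phenyl]-4-{(2RS)-5,7-bis(benzyloxy)-2-[4-(benzyloxy)phenyl]spiro[chromane-3,2'-[1,3]dioxolan]-8-yl}chroman-3-ol (both C2 epimers of the ketal ring) | O(Cc9ccccc9)c1ccc(C2Oc3c(c(OCc9ccccc9)cc(OCc9ccccc9)c3[C@H]3c4c(OCc9ccccc9)cc(OCc9ccccc9)cc4O[C@@H](c4ccc(OCc9ccccc9)cc4)[C@H]3O)CC25OCCO5)cc1 | intermediate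
17 | (2S,3S,4R)-3,5,7-tris(benzyloxy)-2-[4-(benzyloxy)phenyl]-4-{(2RS)-5,7-bis(benzyloxy)-2-[4-(benzyloxy)phenyl]spiro[chromane-3,2'-[1,3]dioxolan]-8-yl}chromane | O(Cc9ccccc9)c1ccc(C2Oc3c(c(OCc9ccccc9)cc(OCc9ccccc9)c3[C@H]3c4c(OCc9ccccc9)cc(OCc9ccccc9)cc4O[C@@H](c4ccc(OCc9ccccc9)cc4)[C@H]3OCc9ccccc9)CC25OCCO5)cc1 | intermediate
18 | (2RS)-5,7-bis(benzyloxy)-2-[4-(benzyloxy)phenyl]-8-{(2S,3S,4R)-3,5,7-tris(benzyloxy)-2-[4-(benzyloxy)phenyl]chroman-4-yl}chroman-3-one | O(Cc9ccccc9)c1ccc(C2Oc3c(c(OCc9ccccc9)cc(OCc9ccccc9)c3[C@H]3c4c(OCc9ccccc9)cc(OCc9ccccc9)cc4O[C@@H](c4ccc(OCc9ccccc9)cc4)[C@H]3OCc9ccccc9)CC2=O)cc1 | intermediate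
19 | 5,7-bis(benzyloxy)-2-[4-(benzyloxy)phenyl]-4-{(2S,3S,4R)-3,4,5,7-tetrakis(benzyloxy)-2-[4-(benzyloxy)phenyl]chroman-8-yl}-8-{(2S,3S,4R)-3,5,7-tris(benzyloxy)-2-[4-(benzyloxy)phenyl]chroman-4-yl}chroman-3-one (C2 and C4 of the ketone ring labile) | O(Cc9ccccc9)c1ccc(C2Oc3c(c(OCc9ccccc9)cc(OCc9ccccc9)c3[C@H]3c4c(OCc9ccccc9)cc(OCc9ccccc9)cc4O[C@@H](c4ccc(OCc9ccccc9)cc4)[C@H]3OCc9ccccc9)C(c3c(OCc9ccccc9)cc(OCc9ccccc9)c4c3O[C@@H](c3ccc(OCc9ccccc9)cc3)[C@@H](OCc9ccccc9)[C@@H]4OCc9ccccc9)C2=O)cc1 | intermediate
20 | (2R,3R,4S)-5,7-bis(benzyloxy)-2-[4-(benzyloxy)phenyl]-4-{(2S,3S,4R)-3,4,5,7-tetrakis(benzyloxy)-2-[4-(benzyloxy)phenyl]chroman-8-yl}-8-{(2S,3S,4R)-3,5,7-tris(benzyloxy)-2-[4-(benzyloxy)phenyl]chroman-4-yl}chroman-3-ol | O(Cc9ccccc9)c1ccc([C@H]2Oc3c(c(OCc9ccccc9)cc(OCc9ccccc9)c3[C@H]3c4c(OCc9ccccc9)cc(OCc9ccccc9)cc4O[C@@H](c4ccc(OCc9ccccc9)cc4)[C@H]3OCc9ccccc9)[C@@H](c3c(OCc9ccccc9)cc(OCc9ccccc9)c4c3O[C@@H](c3ccc(OCc9ccccc9)cc3)[C@@H](OCc9ccccc9)[C@@H]4OCc9ccccc9)[C@H]2O)cc1 | intermediate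
21 | (2R,3R,4S)-2-(4-hydroxyphenyl)-4-[(2S,3S,4R)-3,4,5,7-tetrahydroxy-2-(4-hydroxyphenyl)chroman-8-yl]-8-[(2S,3S,4R)-3,5,7-trihydroxy-2-(4-hydroxyphenyl)chroman-4-yl]chromane-3,5,7-triol (CNP0159291.1) | Oc1ccc([C@H]2Oc3c(c(O)cc(O)c3[C@H]3c4c(O)cc(O)cc4O[C@@H](c4ccc(O)cc4)[C@H]3O)[C@@H](c3c(O)cc(O)c4c3O[C@@H](c3ccc(O)cc3)[C@@H](O)[C@@H]4O)[C@H]2O)cc1 | target

## Step count and least certain steps

Total step count: 17. Longest linear sequence: 13 (steps 1 to 4, 9 and 10, 11 to 17); the ring L branch (steps 5 to 8) joins at step 15.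

Step 16 (key step; steps 5 and 12 use the same reaction type). Most likely to go wrong: epimerisation at C2 of ring M may be slower than reduction in the crowded trimer, so that the reaction behaves as a kinetic resolution and stalls. Alternatively, reduction may run through the 2,4-trans epimer, in which the C4 aryl group turns pseudo-axial to escape the peri C5 benzyloxy group, and erode the all-cis selectivity. A mismatch with the resident rings U and L could also lower facial control. Fallback, from 19 back to 20: 19 is equilibrated with DBU and reduced under substrate control with LiBH(s-Bu)3 (L-Selectride) in THF at −78 °C, which attacks equatorially and should give the two all-cis alcohols, 20 and its diastereomer with the antipodal ring M triad F1. Because rings U and L are already resolved, the two are diastereomers and are separated by chromatography; F1 is returned to 19 with Dess–Martin periodinane and recycled.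

Step 15 (and its twin, step 11). Most likely to go wrong: oxidative addition into the di-ortho-oxygenated C8–Br bond or C–C reductive elimination next to the peri C5 benzyloxy group may fail for steric reasons, leading to hydrodebromination of the bromide and recovery of the ketone; air oxidation of the enolate is a second risk. Fallback, from 12 (with 18) back to 19, by Pinhey arylation: bromine–lithium exchange on 12 (n-BuLi, THF, −78 °C) and quenching with B(OMe)3 give the arylboronic acid F2. Boron–lead exchange with Pb(OAc)4 and catalytic Hg(OAc)2 in CHCl3 gives the aryllead triacetate F3. F3 arylates C4 of the readily enolised benzylic ketone 18 (pyridine, CHCl3, 60 °C) by ligand coupling at tetravalent lead, a process known to transfer 2,6-dioxygenated aryl groups to crowded carbon acids, to give 19.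

Step 17. Most likely to go wrong: reductive cleavage of the benzylic C4–O bond of ring L, or its ionisation on the catalyst surface followed by self-condensation, during the long hydrogenolysis of twelve benzyl ethers. Fallback, from 10 back to 21, with O3 and O4 of ring L carried as silyl ethers that resist hydrogenolysis:
- 10 is oxidised with DDQ in wet CH2Cl2 to the 3,4-trans diol F4 (water adds anti to O3).
- Silylation with TBSOTf and 2,6-lutidine gives the bis(silyl) ether F5.
- F5 is coupled with 18 under the conditions of step 15 to give the trimeric ketone F6.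
- F6 is hydrogenated as in step 16 to the alcohol F7.
- F7 is debenzylated (H2, Pd(OH)2/C, EtOAc/THF) to the ten-fold free phenol F8.
- F8 is desilylated with Et3N·3HF in MeCN/THF to give 21.

Step 5. Most likely to go wrong: low enantiofacial discrimination, because the two α-carbons of 8 (aryl- and oxygen-substituted C2 against the benzylic CH2) are less different than in 2-arylcyclohexanones, or racemisation of C2 that is too slow. Fallback, from 8 back to 9: reduction of 8 with LiBH(s-Bu)3 in THF at −78 °C gives the racemic 2,3-cis alcohol F9, which is resolved by preparative chromatography on a chiral stationary phase; the (2S,3S) half is 9, and the (2R,3R) half is oxidised back to 8 with Dess–Martin periodinane.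

## Further compounds

F1 | step 16 | diastereomer of 20 with the (2S,3S,4R) triad in ring M | O(Cc9ccccc9)c1ccc([C@@H]2Oc3c(c(OCc9ccccc9)cc(OCc9ccccc9)c3[C@H]3c4c(OCc9ccccc9)cc(OCc9ccccc9)cc4O[C@@H](c4ccc(OCc9ccccc9)cc4)[C@H]3OCc9ccccc9)[C@H](c3c(OCc9ccccc9)cc(OCc9ccccc9)c4c3O[C@@H](c3ccc(OCc9ccccc9)cc3)[C@@H](OCc9ccccc9)[C@@H]4OCc9ccccc9)[C@@H]2O)cc1
F2 | step 15 | {(2S,3S,4R)-3,4,5,7-tetrakis(benzyloxy)-2-[4-(benzyloxy)phenyl]chroman-8-yl}boronic acid | OB(O)c1c(OCc3ccccc3)cc(OCc3ccccc3)c2c1O[C@@H](c1ccc(OCc3ccccc3)cc1)[C@@H](OCc1ccccc1)[C@@H]2OCc1ccccc1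
F3 | step 15 | {(2S,3S,4R)-3,4,5,7-tetrakis(benzyloxy)-2-[4-(benzyloxy)phenyl]chroman-8-yl}lead triacetate | CC(=O)O[Pb](OC(C)=O)(OC(C)=O)c1c(OCc3ccccc3)cc(OCc3ccccc3)c2c1O[C@@H](c1ccc(OCc3ccccc3)cc1)[C@@H](OCc1ccccc1)[C@@H]2OCc1ccccc1
F4 | step 17 | (2S,3S,4R)-5,7-bis(benzyloxy)-2-[4-(benzyloxy)phenyl]-8-bromochromane-3,4-diol | Brc1c(OCc3ccccc3)cc(OCc3ccccc3)c2c1O[C@@H](c1ccc(OCc3ccccc3)cc1)[C@@H](O)[C@@H]2O
F5 | step 17 | 3,4-bis(tert-butyldimethylsilyl) ether of F4 (2,3-cis-3,4-trans) | Brc1c(OCc3ccccc3)cc(OCc3ccccc3)c2c1O[C@@H](c1ccc(OCc3ccccc3)cc1)[C@@H](O[Si](C)(C)C(C)(C)C)[C@@H]2O[Si](C)(C)C(C)(C)C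
F6 | step 17 | analogue of 19 with tert-butyldimethylsilyloxy groups at C3 and C4 of ring L | O(Cc9ccccc9)c1ccc(C2Oc3c(c(OCc9ccccc9)cc(OCc9ccccc9)c3[C@H]3c4c(OCc9ccccc9)cc(OCc9ccccc9)cc4O[C@@H](c4ccc(OCc9ccccc9)cc4)[C@H]3OCc9ccccc9)C(c3c(OCc9ccccc9)cc(OCc9ccccc9)c4c3O[C@@H](c3ccc(OCc9ccccc9)cc3)[C@@H](O[Si](C)(C)C(C)(C)C)[C@@H]4O[Si](C)(C)C(C)(C)C)C2=O)cc1
F7 | step 17 | analogue of 20 with tert-butyldimethylsilyloxy groups at C3 and C4 of ring L | O(Cc9ccccc9)c1ccc([C@H]2Oc3c(c(OCc9ccccc9)cc(OCc9ccccc9)c3[C@H]3c4c(OCc9ccccc9)cc(OCc9ccccc9)cc4O[C@@H](c4ccc(OCc9ccccc9)cc4)[C@H]3OCc9ccccc9)[C@@H](c3c(OCc9ccccc9)cc(OCc9ccccc9)c4c3O[C@@H](c3ccc(OCc9ccccc9)cc3)[C@@H](O[Si](C)(C)C(C)(C)C)[C@@H]4O[Si](C)(C)C(C)(C)C)[C@H]2O)cc1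
F8 | step 17 | 21 carrying tert-butyldimethylsilyl ethers on O3 and O4 of ring L | Oc1ccc([C@H]2Oc3c(c(O)cc(O)c3[C@H]3c4c(O)cc(O)cc4O[C@@H](c4ccc(O)cc4)[C@H]3O)[C@@H](c3c(O)cc(O)c4c3O[C@@H](c3ccc(O)cc3)[C@@H](O[Si](C)(C)C(C)(C)C)[C@@H]4O[Si](C)(C)C(C)(C)C)[C@H]2O)cc1
F9 | step 5 | rac-(2R,3R)-5,7-bis(benzyloxy)-2-[4-(benzyloxy)phenyl]chroman-3-ol (racemic 2,3-cis alcohol; both enantiomers written) | O[C@H]1Cc2c(OCc3ccccc3)cc(OCc3ccccc3)cc2O[C@H]1c1ccc(OCc2ccccc2)cc1.O[C@@H]1Cc2c(OCc3ccccc3)cc(OCc3ccccc3)cc2O[C@@H]1c1ccc(OCc2ccccc2)cc1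
A1 | alternative 1 | (2S,3S,4R)-5,7-bis(benzyloxy)-2-[4-(benzyloxy)phenyl]-4-(2-ethoxyethoxy)chroman-3-ol | c1c(OCc3ccccc3)cc(OCc3ccccc3)c2c1O[C@@H](c1ccc(OCc3ccccc3)cc1)[C@@H](O)[C@@H]2OCCOCC
A2 | alternative 2 | (2S,3R)-5,7-bis(benzyloxy)-2-[4-(benzyloxy)phenyl]-3-[(tert-butyldimethylsilyl)oxy]chroman-4-one (2,3-cis) | CC(C)(C)[Si](C)(C)O[C@H]1C(=O)c2c(OCc3ccccc3)cc(OCc3ccccc3)cc2O[C@H]1c1ccc(OCc2ccccc2)cc1
A3 | alternative 3 | [2,4-bis(benzyloxy)-6-hydroxyphenyl]{(2S,3S,4R)-3,4,5,7-tetrakis(benzyloxy)-2-[4-(benzyloxy)phenyl]chroman-8-yl}methanol (carbinol centre undefined) | OC(c1c(O)cc(OCc3ccccc3)cc1OCc1ccccc1)c1c(OCc3ccccc3)cc(OCc3ccccc3)c2c1O[C@@H](c1ccc(OCc3ccccc3)cc1)[C@@H](OCc1ccccc1)[C@@H]2OCc1ccccc1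
A4 | alternative 3 | o-quinone methide from A3: 3,5-bis(benzyloxy)-6-({(2S,3S,4R)-3,4,5,7-tetrakis(benzyloxy)-2-[4-(benzyloxy)phenyl]chroman-8-yl}methylidene)cyclohexa-2,4-dien-1-one | O=C1C=C(OCc3ccccc3)C=C(OCc3ccccc3)C1=Cc1c(OCc3ccccc3)cc(OCc3ccccc3)c2c1O[C@@H](c1ccc(OCc3ccccc3)cc1)[C@@H](OCc1ccccc1)[C@@H]2OCc1ccccc1
A5 | alternative 3 | (Z)-2-[4-(benzyloxy)phenyl]ethenyl acetate | CC(=O)O/C=C\c1ccc(OCc2ccccc2)cc1
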